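**Assumption:** C3 of the target is (S), as read from the SMILES. The sense of induction of the nickel/pybox arylation on the cyclic α-bromoketone cannot be predicted with certainty, so the ligand antipode that gives 3S is fixed by one analytical test coupling (both antipodes are commercial), and the route is written for that antipode.

## Retrosynthetic overview

1. Target ⇐ fluoride desilylation of its tris-TBS ether (TBS = tert-butyldimethylsilyl); C3 is already 3S at that point.
2. Key C3–C1′ bond: a racemic 3-bromochroman-4-one (enolonium equivalent of ring C) is joined to the ring B arylzinc by a stereoconvergent nickel/chiral pybox arylation. This joins two natively nucleophilic carbons and sets the only stereocentre.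
3. Bromoketone ⇐ 6-prenyl-5,7-dioxygenated chroman-4-one (silyl enol ether, then NBS) ⇐ C6 iodination ortho to the chelated 5-OH, then Stille prenylation ⇐ 5,7-dihydroxychroman-4-one.
4. Ring B zinc reagent ⇐ 2,4,6-tribromoanisole by two ortho-selective Br/Mg exchanges (prenyl, then OH); the bromide para to OMe is kept for zinc.
5. Ring order: ring C is the only ring made, in the first step (phloroglucinol + 3-chloropropanoic acid); rings A and B are bought as arenes.

## Route

**Step 1**
Reactants: 1 phloroglucinol; 2 3-chloropropanoic acid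
Product: 4 5,7-dihydroxychroman-4-one, via chloroketone 3 (not isolated)
Conditions: TfOH, 80 °C, 1 h; then 2 M NaOH aq, 0 °C to rt; HCl to pH 3
Reagents that add atoms: none
Why: Friedel–Crafts C-acylation of the symmetric triphenol in TfOH gives the aryl 2-chloroethyl ketone, and NaOH closes ring C by intramolecular Williamson (SN2) O-alkylation; the symmetry of 1 leaves no regiochemical question.

**Step 2**
Reactants: 4 5,7-dihydroxychroman-4-one
Product: 5 7-[(tert-butyldimethylsilyl)oxy]-5-hydroxychroman-4-one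
Conditions: TBSCl (1.05 equiv), imidazole, DMF, 0 °C
Reagents that add atoms: tert-butyldimethylsilyl chloride (TBSCl), CC(C)(C)[Si](C)(C)Cl
Why: Selective O-silylation; the 5-OH is locked in a hydrogen bond to the C4 carbonyl, so only the free 7-OH reacts.

**Step 3**
Reactants: 5 7-[(tert-butyldimethylsilyl)oxy]-5-hydroxychroman-4-one
Product: 6 7-[(tert-butyldimethylsilyl)oxy]-5-hydroxy-6-iodochroman-4-one
Conditions: NIS (1.05 equiv), DMF, 0 °C to rt, dark
Reagents that add atoms: N-iodosuccinimide (NIS), O=C1CCC(=O)N1I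
Why: Electrophilic aromatic iodination goes ortho to the free chelated 5-OH (C6), the established site for 5-hydroxy-7-O-substituted chromones and flavones, whereas C8 is preferred only when O5 is capped.

**Step 4**
Reactants: 6 7-[(tert-butyldimethylsilyl)oxy]-5-hydroxy-6-iodochroman-4-one; 7 tributyl(3-methylbut-2-en-1-yl)stannane
Product: 8 7-[(tert-butyldimethylsilyl)oxy]-5-hydroxy-6-(3-methylbut-2-en-1-yl)chroman-4-one
Conditions: Pd(PPh3)4 (5 mol %), toluene (degassed), 100 °C
Reagents that add atoms: none
Why: Stille coupling under neutral conditions (zerovalent palladium inserts into the C6–I bond, the prenyl group is transferred from tin, and reductive elimination at the less hindered allyl terminus gives the linear prenyl arene) leaves the silyl ether and the base-sensitive ring C untouched.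

**Step 5**
Reactants: 8 7-[(tert-butyldimethylsilyl)oxy]-5-hydroxy-6-(3-methylbut-2-en-1-yl)chroman-4-one
Product: 10 rac-3-bromo-5,7-bis[(tert-butyldimethylsilyl)oxy]-6-(3-methylbut-2-en-1-yl)chroman-4-one, via silyl enol ether 9 (not isolated)
Conditions: TBSOTf (2.4 equiv), Et3N (2.6 equiv), CH2Cl2, 0 °C to rt; then NBS (1.05 equiv), THF, −78 °C; cold aq NaHCO3/Na2S2O3 quench
Reagents that add atoms: tert-butyldimethylsilyl triflate (TBSOTf), CC(C)(C)[Si](C)(C)OS(=O)(=O)C(F)(F)F; N-bromosuccinimide (NBS), O=C1CCC(=O)N1Br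
Why: Silyl triflate/amine soft enolisation caps the hindered 5-OH and forms the silyl enol ether, which is far more nucleophilic than the prenyl alkene or C8 and is brominated at C3 by NBS at −78 °C (electrophilic α-halogenation of an enol silane), giving the α-bromoketone that serves as the enolonium equivalent; the cold buffered quench avoids loss of HBr to the chromone.

**Step 6**
Reactants: 11 2,4,6-tribromoanisole; 12 prenyl bromide (1-bromo-3-methylbut-2-ene)
Product: 14 1,5-dibromo-2-methoxy-3-(3-methylbut-2-en-1-yl)benzene, via aryl Grignard 13 (not isolated)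
Conditions: iPrMgCl·LiCl (1.05 equiv), THF, −20 °C; then Li2CuCl4 (3 mol %), 12, −20 °C to rt
Reagents that add atoms: none
Why: Br/Mg exchange is directed to a bromide ortho to the coordinating, inductively activating OMe, and the copper-catalysed allylic substitution of the aryl Grignard on prenyl bromide takes place at the unhindered CH2 terminus (SN2), giving the linear prenyl arene.

**Step 7**
Reactants: 14 1,5-dibromo-2-methoxy-3-(3-methylbut-2-en-1-yl)benzene
Product: 17 5-bromo-2-methoxy-3-(3-methylbut-2-en-1-yl)phenol, via aryl Grignard 15 (not isolated), via arylboronate 16 (not isolated)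
Conditions: iPrMgCl·LiCl (1.1 equiv), THF, 0 °C to rt; B(OMe)3, −78 °C to rt; then 30% H2O2, 2 M NaOH aq, 0 °C; aq NH4Cl
Reagents that add atoms: hydrogen peroxide, OO
Why: A second ortho-directed Br/Mg exchange (the bromide para to OMe stays), borylation, and oxidative 1,2-migration from boron to oxygen with basic peroxide, which does not epoxidise the electron-rich prenyl alkene, give the phenol.

**Step 8**
Reactants: 17 5-bromo-2-methoxy-3-(3-methylbut-2-en-1-yl)phenol
Product: 18 [5-bromo-2-methoxy-3-(3-methylbut-2-en-1-yl)phenoxy](tert-butyl)dimethylsilane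
Conditions: TBSCl (1.2 equiv), imidazole, DMF, rt
Reagents that add atoms: tert-butyldimethylsilyl chloride (TBSCl), CC(C)(C)[Si](C)(C)Cl
Why: Standard phenol O-silylation; the silyl ether tolerates the magnesium and zinc reagents of the next step and is removed together with the other two at the end.

**Step 9**
Reactants: 10 rac-3-bromo-5,7-bis[(tert-butyldimethylsilyl)oxy]-6-(3-methylbut-2-en-1-yl)chroman-4-one; 18 [5-bromo-2-methoxy-3-(3-methylbut-2-en-1-yl)phenoxy](tert-butyl)dimethylsilane
Product: 21 (3S)-5,7-bis[(tert-butyldimethylsilyl)oxy]-3-[3-[(tert-butyldimethylsilyl)oxy]-4-methoxy-5-(3-methylbut-2-en-1-yl)phenyl]-6-(3-methylbut-2-en-1-yl)chroman-4-one, via aryl Grignard 19 (not isolated), via arylzinc iodide 20 (not isolated)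
Conditions: 18 (1.3 equiv), Mg turnings, LiCl, THF, rt; ZnI2, THF, 0 °C; then 10 (1.0 equiv), NiCl2(MeOCH2CH2OMe) (5 mol %), Ph-pybox [2,6-bis(4-phenyl-4,5-dihydrooxazol-2-yl)pyridine, antipode per assumption] (6.5 mol %), DME/THF, −30 °C, 24 h
Reagents that add atoms: none
Why: Proposed new method: the α-bromoketone acts as an enolonium (α-acyl cation) equivalent, so that C3 and the ring B carbon, both natively nucleophilic, are joined; monovalent nickel abstracts bromine from either enantiomer of 10 to give the same planar C3 α-keto radical, which is captured by the chiral (pybox)nickel aryl, and reductive elimination from trivalent nickel forms the C3–aryl bond and sets 3S under catalyst control, while the non-basic zinc reagent at −30 °C does not enolise the product; the closest known reaction type is the stereoconvergent nickel/pybox Negishi arylation of racemic acyclic α-bromo aryl ketones with ArZnI, extended here to a cyclic, doubly ortho-oxygenated aryl ketone.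

**Step 10**
Reactants: 21 (3S)-tris-silyl isoflavanone
Product: 22 (3S)-5,7-dihydroxy-3-[3-hydroxy-4-methoxy-5-(3-methylbut-2-en-1-yl)phenyl]-6-(3-methylbut-2-en-1-yl)chroman-4-one
Conditions: Et3N·3HF (excess), THF, 0 °C to rt
Reagents that add atoms: none
Why: Fluoride-driven Si–O cleavage (global desilylation) under slightly acidic, non-basic conditions frees the three phenols without enolising C3 or protonating the prenyl alkenes, so the 3S centre is kept.

## Compound list

1 | phloroglucinol | Oc1cc(O)cc(O)c1 | starting material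
2 | 3-chloropropanoic acid | OC(=O)CCCl | starting material
3 | 3-chloro-1-(2,4,6-trihydroxyphenyl)propan-1-one | O=C(CCCl)c1c(O)cc(O)cc1O | intermediate
4 | 5,7-dihydroxychroman-4-one | O=C1CCOc2cc(O)cc(O)c12 | intermediate
5 | 7-[(tert-butyldimethylsilyl)oxy]-5-hydroxychroman-4-one | O=C1CCOc2cc(O[Si](C)(C)C(C)(C)C)cc(O)c12 | intermediate
6 | 7-[(tert-butyldimethylsilyl)oxy]-5-hydroxy-6-iodochroman-4-one | O=C1CCOc2cc(O[Si](C)(C)C(C)(C)C)c(I)c(O)c12 | intermediate
7 | tributyl(3-methylbut-2-en-1-yl)stannane | CCCC[Sn](CCCC)(CCCC)CC=C(C)C | starting material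
8 | 7-[(tert-butyldimethylsilyl)oxy]-5-hydroxy-6-(3-methylbut-2-en-1-yl)chroman-4-one | O=C1CCOc2cc(O[Si](C)(C)C(C)(C)C)c(CC=C(C)C)c(O)c12 | intermediate
9 | 4,5,7-tris[(tert-butyldimethylsilyl)oxy]-6-(3-methylbut-2-en-1-yl)-2H-chromene | CC(C)=CCc1c(O[Si](C)(C)C(C)(C)C)cc2OCC=C(O[Si](C)(C)C(C)(C)C)c2c1O[Si](C)(C)C(C)(C)C | intermediate
10 | rac-3-bromo-5,7-bis[(tert-butyldimethylsilyl)oxy]-6-(3-methylbut-2-en-1-yl)chroman-4-one | O=C1C(Br)COc2cc(O[Si](C)(C)C(C)(C)C)c(CC=C(C)C)c(O[Si](C)(C)C(C)(C)C)c12 | intermediate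
11 | 2,4,6-tribromoanisole (1,3,5-tribromo-2-methoxybenzene) | COc1c(Br)cc(Br)cc1Br | starting material
12 | prenyl bromide (1-bromo-3-methylbut-2-ene) | CC(C)=CCBr | starting material
13 | (3,5-dibromo-2-methoxyphenyl)magnesium chloride | COc1c(Br)cc(Br)cc1[Mg]Cl | intermediate
14 | 1,5-dibromo-2-methoxy-3-(3-methylbut-2-en-1-yl)benzene | COc1c(Br)cc(Br)cc1CC=C(C)C | intermediate
15 | [5-bromo-2-methoxy-3-(3-methylbut-2-en-1-yl)phenyl]magnesium chloride | COc1c([Mg]Cl)cc(Br)cc1CC=C(C)C | intermediate
16 | dimethyl [5-bromo-2-methoxy-3-(3-methylbut-2-en-1-yl)phenyl]boronate | COc1c(B(OC)OC)cc(Br)cc1CC=C(C)C | intermediate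
17 | 5-bromo-2-methoxy-3-(3-methylbut-2-en-1-yl)phenol | COc1c(O)cc(Br)cc1CC=C(C)C | intermediate
18 | [5-bromo-2-methoxy-3-(3-methylbut-2-en-1-yl)phenoxy](tert-butyl)dimethylsilane | COc1c(O[Si](C)(C)C(C)(C)C)cc(Br)cc1CC=C(C)C | intermediate
19 | [3-[(tert-butyldimethylsilyl)oxy]-4-methoxy-5-(3-methylbut-2-en-1-yl)phenyl]magnesium bromide | COc1c(O[Si](C)(C)C(C)(C)C)cc([Mg]Br)cc1CC=C(C)C | intermediate
20 | [3-[(tert-butyldimethylsilyl)oxy]-4-methoxy-5-(3-methylbut-2-en-1-yl)phenyl]zinc iodide | COc1c(O[Si](C)(C)C(C)(C)C)cc([Zn]I)cc1CC=C(C)C | intermediate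
21 | (3S)-5,7-bis[(tert-butyldimethylsilyl)oxy]-3-[3-[(tert-butyldimethylsilyl)oxy]-4-methoxy-5-(3-methylbut-2-en-1-yl)phenyl]-6-(3-methylbut-2-en-1-yl)chroman-4-one | COc1c(O[Si](C)(C)C(C)(C)C)cc([C@H]2COc3cc(O[Si](C)(C)C(C)(C)C)c(CC=C(C)C)c(O[Si](C)(C)C(C)(C)C)c3C2=O)cc1CC=C(C)C | intermediate
22 | (3S)-5,7-dihydroxy-3-[3-hydroxy-4-methoxy-5-(3-methylbut-2-en-1-yl)phenyl]-6-(3-methylbut-2-en-1-yl)chroman-4-one | COc1c(O)cc([C@H]2COc3cc(O)c(CC=C(C)C)c(O)c3C2=O)cc1CC=C(C)C | target

## Step count and risks

Total steps: 10. Longest linear sequence: 7 (steps 1 to 5, then 9 and 10); the ring B branch is steps 6 to 8.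

**Most likely to fail, first: step 9.** The cyclic, doubly ortho-oxygenated bromoketone lies outside the proven scope of the nickel arylation; the risks are low enantioselectivity, reduction to the debrominated ketone, and loss of HBr to the chromone.
Fallback (sets out from 8 and 18, comes back at 21): the stereocentre is set by enantioselective protonation instead of by the C–C coupling. Phenol-only silylation of 8 (TBSOTf, 2,6-lutidine, CH2Cl2, −78 °C) gives 5,7-bis[(tert-butyldimethylsilyl)oxy]-6-(3-methylbut-2-en-1-yl)chroman-4-one F1. Enolate α-arylation of F1 with bromide 18 under zerovalent palladium catalysis (Pd2(dba)3, P(t-Bu)3, LiHMDS, toluene, 50 °C) gives the racemic tris-silyl isoflavanone F2. TBSOTf/Et3N converts it into the tetrasubstituted silyl enol ether 3-aryl-4,5,7-tris(silyloxy)-2H-chromene F3. A chiral BINOL-derived N-triflyl thiophosphoramide (5 mol %) with phenol as the stoichiometric proton source in toluene then protonates C3 enantioselectively to give 21.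

**Second: step 5.** NBS may attack the prenyl alkene or C8, silylation of the hindered 5-OH may be incomplete, and the bromoketone may lose HBr.
Fallback (sets out from 8 and 18, comes back at 21): the polarity reversal is moved from the ketone to the arene, so no α-bromination is needed. Only the first half of step 5 is run and the silyl enol ether 9 is isolated by non-aqueous work-up. Bromide 18 is converted (n-BuLi, THF, −78 °C; B(OiPr)3; aq NH4Cl) into [3-[(tert-butyldimethylsilyl)oxy]-4-methoxy-5-(3-methylbut-2-en-1-yl)phenyl]boronic acid F4. Boron-to-iodine exchange with mesityl iodine diacetate and BF3·OEt2 (CH2Cl2, −78 to 0 °C, short contact to spare the prenyl group) gives the aryl(mesityl)iodonium tetrafluoroborate F5, an aryl cation equivalent built on trivalent iodine. Enantioselective arylation of 9 with F5 (Cu(OTf)2, 10 mol %, chiral bis(oxazoline) ligand, CH2Cl2, −20 °C to rt) proceeds through a trivalent copper aryl and gives 21 directly.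

**Third: step 4.** The iodide is flanked by two ortho substituents, and prenyl transfer from tin can give some branched (1,1-dimethylallyl) product.
Fallback (sets out from 5, comes back at 8; iodide 6 is not needed): Mitsunobu O-allylation of the chelated 5-OH of 5 (allyl alcohol, PPh3, DIAD, THF) gives 5-(allyloxy)-7-[(tert-butyldimethylsilyl)oxy]chroman-4-one F6. Thermal aromatic Claisen rearrangement (N,N-diethylaniline, 190 °C) can reach only C6, the single free ortho position, and gives 6-allyl-7-[(tert-butyldimethylsilyl)oxy]-5-hydroxychroman-4-one F7. Cross-metathesis of F7 with excess 2-methylbut-2-ene (second-generation Grubbs catalyst, (H2IMes)(PCy3)Cl2Ru=CHPh, 5 mol %, CH2Cl2, 40 °C) turns the allyl group into prenyl and gives 8.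

## Further compounds

F1 | step 9 | 5,7-bis[(tert-butyldimethylsilyl)oxy]-6-(3-methylbut-2-en-1-yl)chroman-4-one | O=C1CCOc2cc(O[Si](C)(C)C(C)(C)C)c(CC=C(C)C)c(O[Si](C)(C)C(C)(C)C)c12
F2 | step 9 | rac-5,7-bis[(tert-butyldimethylsilyl)oxy]-3-[3-[(tert-butyldimethylsilyl)oxy]-4-methoxy-5-(3-methylbut-2-en-1-yl)phenyl]-6-(3-methylbut-2-en-1-yl)chroman-4-one | COc1c(O[Si](C)(C)C(C)(C)C)cc(C2COc3cc(O[Si](C)(C)C(C)(C)C)c(CC=C(C)C)c(O[Si](C)(C)C(C)(C)C)c3C2=O)cc1CC=C(C)C
F3 | step 9 | 4,5,7-tris[(tert-butyldimethylsilyl)oxy]-3-[3-[(tert-butyldimethylsilyl)oxy]-4-methoxy-5-(3-methylbut-2-en-1-yl)phenyl]-6-(3-methylbut-2-en-1-yl)-2H-chromene | COc1c(O[Si](C)(C)C(C)(C)C)cc(C2=C(O[Si](C)(C)C(C)(C)C)c3c(O[Si](C)(C)C(C)(C)C)c(CC=C(C)C)c(O[Si](C)(C)C(C)(C)C)cc3OC2)cc1CC=C(C)C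
F4 | step 5 | [3-[(tert-butyldimethylsilyl)oxy]-4-methoxy-5-(3-methylbut-2-en-1-yl)phenyl]boronic acid | COc1c(O[Si](C)(C)C(C)(C)C)cc(B(O)O)cc1CC=C(C)C
F5 | step 5 | [3-[(tert-butyldimethylsilyl)oxy]-4-methoxy-5-(3-methylbut-2-en-1-yl)phenyl](2,4,6-trimethylphenyl)iodonium tetrafluoroborate | COc1c(O[Si](C)(C)C(C)(C)C)cc([I+]c2c(C)cc(C)cc2C)cc1CC=C(C)C.F[B-](F)(F)F
F6 | step 4 | 5-(allyloxy)-7-[(tert-butyldimethylsilyl)oxy]chroman-4-one | O=C1CCOc2cc(O[Si](C)(C)C(C)(C)C)cc(OCC=C)c12
F7 | step 4 | 6-allyl-7-[(tert-butyldimethylsilyl)oxy]-5-hydroxychroman-4-one | O=C1CCOc2cc(O[Si](C)(C)C(C)(C)C)c(CC=C)c(O)c12
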